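**Plan**

- Retrosynthetic cuts, in order: C4–C4a of the tetralone (this opens the cyclohexanone ring to a racemic diaryl carbinol), then C1–C8a (aryllithium + γ-lactone), then C3–C4 (ester homoenolate + naphthaldehyde), then the formyl carbon–naphthalene C1 bond.
- Forward: the naphthalene ring is bought as symmetric 1,5-dimethoxynaphthalene, formylated, and its two oxygens are told apart. The C1–C3 chain is added as a lactone, the bought catechol ring is joined as an aryllithium, and the cyclohexanone ring is closed last, which gives the target itself.
- Enabling feature: naphthalene C4–OH is para to naphthalene C1, so the carbinol carbon on C1 (tetralone C4) ionises to a planar 1,4-naphthoquinone methide. In the catechol ring C7–OH is para to C4a, so C4a is its nucleophilic carbon, and the C1–C2–C3 tether allows only a six-membered closure.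
- Stereochemistry: C4, the only stereocentre, is set in the ring closure. Both enantiomers of the carbinol (and its lactol forms) pass through the same methide and a chiral Brønsted acid anion chooses the face, so no earlier step needs stereocontrol.
- The closure is the intramolecular form of the cation–arene coupling by which such naphthyl-tetralones presumably arise in nature.

Key step: step 8

Assumption: the sense of induction of the chiral acid in step 8 cannot be fixed on paper; the route is written for the catalyst enantiomer that leads to the (S)-tetralone, to be identified by a first run.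

**Route**

Step 1
Reactants: 1 1,5-dimethoxynaphthalene
Product: 3 4,8-dimethoxynaphthalene-1-carbaldehyde, via iminium chloride 2 (not isolated)
Conditions: POCl3 (1.3 equiv), DMF, 0 → 90 °C; then H2O, 0 °C → rt
Reagents that add atoms: N,N-dimethylformamide CN(C)C=O; water O
Why: Vilsmeier–Haack formylation, in which the chloroiminium ion attacks the position para to one methoxy group of the symmetric diether (C4 and C8 are equivalent) and the iminium group of 2 shuts off a second formylation.

Step 2
Reactants: 3 4,8-dimethoxynaphthalene-1-carbaldehyde
Product: 4 4-hydroxy-8-methoxynaphthalene-1-carbaldehyde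
Conditions: NaSEt (1.5 equiv), DMF, 100 °C; then 1 M HCl
Reagents that add atoms: none
Why: SN2 O-demethylation by thiolate, selective because the C4 methoxy is para to the formyl group and leaves as a vinylogous carboxylate while the peri C8 methoxy is not conjugated to it, and the naphtholate formed resists a second cleavage.

Step 3
Reactants: 4 4-hydroxy-8-methoxynaphthalene-1-carbaldehyde
Product: 5 4-(allyloxy)-8-methoxynaphthalene-1-carbaldehyde
Conditions: allyl bromide (1.2 equiv), K2CO3, DMF, rt
Reagents that add atoms: allyl bromide C=CCBr
Why: Williamson etherification of the acidic naphthol, with allyl chosen because it survives organolithium reagents and is removed later under neutral Pd(0) conditions.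

Step 4
Reactants: 5 4-(allyloxy)-8-methoxynaphthalene-1-carbaldehyde; 6 (3-ethoxy-3-oxopropyl)zinc bromide (commercial THF solution)
Product: 9 5-[4-(allyloxy)-8-methoxynaphthalen-1-yl]dihydrofuran-2(3H)-one (racemic), via silyl ether 7 (not isolated), via hydroxy ester 8 (not isolated)
Conditions: 6 (1.5 equiv), Me3SiCl (2 equiv), THF/DMA, 0 °C → rt; then TsOH·H2O (cat.), toluene, 60 °C
Reagents that add atoms: none
Why: Me3SiCl-promoted carbonyl addition of the zinc ester homoenolate gives silyl ether 7, and acid removes the silyl group and lactonises hydroxy ester 8; the carbinol centre is left racemic on purpose because step 8 is stereoconvergent.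

Step 5
Reactants: 10 3-bromobenzene-1,2-diol
Product: 11 1,2-bis(allyloxy)-3-bromobenzene
Conditions: allyl bromide (2.4 equiv), K2CO3, DMF, 50 °C
Reagents that add atoms: allyl bromide C=CCBr
Why: double Williamson etherification of the catechol, which masks both acidic hydroxyls for the lithiation in step 6.

Step 6
Reactants: 11 1,2-bis(allyloxy)-3-bromobenzene; 9 5-[4-(allyloxy)-8-methoxynaphthalen-1-yl]dihydrofuran-2(3H)-one
Product: 13 1-[2,3-bis(allyloxy)phenyl]-4-[4-(allyloxy)-8-methoxynaphthalen-1-yl]-4-hydroxybutan-1-one (racemic), via aryllithium 12 (not isolated)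
Conditions: n-BuLi (1.05 equiv), THF, −78 °C, 15 min; then 9, THF, −78 °C; AcOH, −78 °C → rt
Reagents that add atoms: none
Why: bromine–lithium exchange followed by single addition of the aryllithium to the lactone carbonyl, where the lithium lactolate is stable at −78 °C and releases the ketone only on quench, which should prevent a second addition.

Step 7
Reactants: 13 1-[2,3-bis(allyloxy)phenyl]-4-[4-(allyloxy)-8-methoxynaphthalen-1-yl]-4-hydroxybutan-1-one
Product: 14 1-(2,3-dihydroxyphenyl)-4-hydroxy-4-(4-hydroxy-8-methoxynaphthalen-1-yl)butan-1-one (racemic)
Conditions: Pd(PPh3)4 (5 mol%), morpholine (10 equiv), degassed THF, rt; pH 6 buffer work-up, used crude under Ar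
Reagents that add atoms: none
Why: Tsuji–Trost-type deallylation, in which Pd(0) ionises the three aryl allyl ethers to π-allyl complexes that morpholine intercepts, under conditions mild enough that the acid-labile p-hydroxybenzylic alcohol is not ionised.

Step 8
Reactants: 14 1-(2,3-dihydroxyphenyl)-4-hydroxy-4-(4-hydroxy-8-methoxynaphthalen-1-yl)butan-1-one
Product: 16 (S)-7,8-dihydroxy-4-(4-hydroxy-8-methoxynaphthalen-1-yl)-3,4-dihydronaphthalen-1(2H)-one, via quinone methide 15 (not isolated)
Conditions: 3,3'-bis(2,4,6-triisopropylphenyl)-1,1'-binaphthyl-2,2'-diyl N-triflylphosphoramide (10 mol%, the enantiomer that gives the (S)-tetralone), 5 Å MS, CH2Cl2 (0.02 M), −20 °C → rt, Ar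
Reagents that add atoms: none
Why: Proposed new method: the chiral acid protonates the benzylic hydroxyl of 14 (open or lactol form), water leaves with the push of the naphthol oxygen para to the carbinol carbon, and both enantiomers converge on the planar quinone methide 15, held by the phosphoramidate anion as a hydrogen-bonded contact ion pair; C6' of the aryl ketone (the future C4a, para to the 3'-hydroxyl) then adds to the methide carbon and both rings regain aromaticity, so the C–C bond formation is not reversed. The closest known reaction type is the chiral phosphoric acid-catalysed, enantioconvergent 1,6-addition of electron-rich arenes to p-quinone methides formed in the flask from racemic p-hydroxybenzyl alcohols, known between two molecules, together with the achiral acid cyclodehydration of 4-aryl-4-hydroxybutyl arenes to 1-aryltetralins. The ring C1–C2–C3–C4–C4a–C8a closes in the 6-exo-trig mode (Friedel–Crafts 1,6-addition; the methide C=C is exocyclic to the new ring). The stereocentre C4 is controlled by the chiral anion, which covers one face of the methide carbon; the peri methoxy group allows only the E-methide (chain syn to naphthalene C2–H), so only one ion-pair geometry has to be discriminated. The step needs site selectivity and enantioface selectivity: the three-carbon tether lets only C6' reach the methide carbon through a six-membered transition state, and attack by the ketone, phenol or water oxygen is reversible under the acid and returns to 15. It also needs the chiral pathway to outrun an uncatalysed one, which low temperature, a non-polar solvent and sieves should secure.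

**Compound list**

1 | 1,5-dimethoxynaphthalene | COc1cccc2c(OC)cccc12 | starting material
2 | N-[(4,8-dimethoxynaphthalen-1-yl)methylidene]-N-methylmethanaminium chloride | COc1ccc(C=[N+](C)C)c2c(OC)cccc12.[Cl-] | intermediate
3 | 4,8-dimethoxynaphthalene-1-carbaldehyde | COc1ccc(C=O)c2c(OC)cccc12 | intermediate
4 | 4-hydroxy-8-methoxynaphthalene-1-carbaldehyde | COc1cccc2c(O)ccc(C=O)c12 | intermediate
5 | 4-(allyloxy)-8-methoxynaphthalene-1-carbaldehyde | COc1cccc2c(OCC=C)ccc(C=O)c12 | intermediate
6 | (3-ethoxy-3-oxopropyl)zinc bromide | CCOC(=O)CC[Zn]Br | starting material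
7 | ethyl 4-[4-(allyloxy)-8-methoxynaphthalen-1-yl]-4-[(trimethylsilyl)oxy]butanoate (racemic) | CCOC(=O)CCC(O[Si](C)(C)C)c1ccc(OCC=C)c2cccc(OC)c12 | intermediate
8 | ethyl 4-[4-(allyloxy)-8-methoxynaphthalen-1-yl]-4-hydroxybutanoate (racemic) | CCOC(=O)CCC(O)c1ccc(OCC=C)c2cccc(OC)c12 | intermediate
9 | 5-[4-(allyloxy)-8-methoxynaphthalen-1-yl]dihydrofuran-2(3H)-one (racemic) | O=C1CCC(O1)c2ccc(OCC=C)c3cccc(OC)c23 | intermediate
10 | 3-bromobenzene-1,2-diol | Oc1cccc(Br)c1O | starting material
11 | 1,2-bis(allyloxy)-3-bromobenzene | C=CCOc1cccc(Br)c1OCC=C | intermediate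
12 | [2,3-bis(allyloxy)phenyl]lithium | [Li]c1cccc(OCC=C)c1OCC=C | intermediate
13 | 1-[2,3-bis(allyloxy)phenyl]-4-[4-(allyloxy)-8-methoxynaphthalen-1-yl]-4-hydroxybutan-1-one (racemic; in equilibrium with its cyclic hemiketal) | C=CCOc1cccc(C(=O)CCC(O)c2ccc(OCC=C)c3cccc(OC)c23)c1OCC=C | intermediate
14 | 1-(2,3-dihydroxyphenyl)-4-hydroxy-4-(4-hydroxy-8-methoxynaphthalen-1-yl)butan-1-one (racemic; in equilibrium with its cyclic hemiketal) | COc1cccc2c(O)ccc(C(O)CCC(=O)c3cccc(O)c3O)c12 | intermediate
15 | (E)-4-[4-(2,3-dihydroxyphenyl)-4-oxobutylidene]-5-methoxynaphthalen-1(4H)-one | COc1cccc2C(=O)C=C/C(=C\CCC(=O)c3cccc(O)c3O)c12 | intermediate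
16 | (S)-7,8-dihydroxy-4-(4-hydroxy-8-methoxynaphthalen-1-yl)-3,4-dihydronaphthalen-1(2H)-one | COc1cccc2c(O)ccc([C@@H]3CCC(=O)c4c3ccc(O)c4O)c12 | target

**Count**

Total steps: 8. Longest linear sequence: 7 steps (steps 1, 2, 3, 4, 6, 7, 8).

**Steps most likely to fail**

Step 8. The ring carbon ortho to the ketone may add too slowly inside the chiral ion pair, so that intermolecular arylation or an unselective background closure takes over, or the face selection may be poor. The fallback sets out from 14 and comes back at 16. Cyclodehydration of 14 with an achiral strong acid (TfOH cat., HFIP, rt), a known dehydrative Friedel–Crafts alkylation of benzylic alcohols, should give through the same methide 15 the racemic tetralone rac-7,8-dihydroxy-4-(4-hydroxy-8-methoxynaphthalen-1-yl)-3,4-dihydronaphthalen-1(2H)-one F1. The enantiomers are then separated by preparative chromatography on a chiral stationary phase to give 16, and the (R)-enantiomer (R)-7,8-dihydroxy-4-(4-hydroxy-8-methoxynaphthalen-1-yl)-3,4-dihydronaphthalen-1(2H)-one F2 is set aside. The source of configuration thus changes from asymmetric induction to resolution.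

Step 2. The thiolate may cleave the wrong methyl ether or both, or may attack the formyl-activated ring. The fallback sets out from 1 and comes back at 5; it tells the two oxygens apart before the carbon substituent is put in. Mono-demethylation of symmetric 1 (NaSEt 1 equiv, DMF, 130 °C), where no regiochemical choice exists and the naphtholate resists a second cleavage, should give 5-methoxynaphthalen-1-ol F3. Bromination para to the free hydroxyl (NBS, MeCN, −20 °C) should give 4-bromo-5-methoxynaphthalen-1-ol F4. O-allylation (allyl bromide, K2CO3, DMF) gives 1-(allyloxy)-4-bromo-5-methoxynaphthalene F5. Bromine–lithium exchange (n-BuLi, THF, −78 °C) to [4-(allyloxy)-8-methoxynaphthalen-1-yl]lithium F6 and quench with DMF then give 5.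

Step 6. The lactolate may collapse early and take up a second aryllithium, or the lactone may be enolised instead of attacked. The fallback sets out from 9 and comes back at 13. The lactone is opened with Me(MeO)NH·HCl/AlMe3 (CH2Cl2, 0 °C) to the hydroxy Weinreb amide 4-[4-(allyloxy)-8-methoxynaphthalen-1-yl]-4-hydroxy-N-methoxy-N-methylbutanamide F7. F7 is treated at −78 °C with 2.2 equiv of aryllithium 12, the first equivalent capping the hydroxyl. The chelated tetrahedral adduct cannot collapse before work-up, which excludes over-addition, and an acidic quench should give 13.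

**Further compounds**

F1 | step 8 | rac-7,8-dihydroxy-4-(4-hydroxy-8-methoxynaphthalen-1-yl)-3,4-dihydronaphthalen-1(2H)-one | COc1cccc2c(O)ccc(C3CCC(=O)c4c3ccc(O)c4O)c12
F2 | step 8 | (R)-7,8-dihydroxy-4-(4-hydroxy-8-methoxynaphthalen-1-yl)-3,4-dihydronaphthalen-1(2H)-one | COc1cccc2c(O)ccc([C@H]3CCC(=O)c4c3ccc(O)c4O)c12
F3 | step 2 | 5-methoxynaphthalen-1-ol | COc1cccc2c(O)cccc12
F4 | step 2 | 4-bromo-5-methoxynaphthalen-1-ol | COc1cccc2c(O)ccc(Br)c12
F5 | step 2 | 1-(allyloxy)-4-bromo-5-methoxynaphthalene | COc1cccc2c(OCC=C)ccc(Br)c12
F6 | step 2 | [4-(allyloxy)-8-methoxynaphthalen-1-yl]lithium | [Li]c1ccc(OCC=C)c2cccc(OC)c12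
F7 | step 6 | 4-[4-(allyloxy)-8-methoxynaphthalen-1-yl]-4-hydroxy-N-methoxy-N-methylbutanamide | CON(C)C(=O)CCC(O)c1ccc(OCC=C)c2cccc(OC)c12
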